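**Plan**

- Retrosynthesis: ring B is opened at C9–C10 (cation–olefin closure onto a C10 cation). Ring A is then contracted by returning C4 from C5 to C10, which leaves a 1,2,2-trimethylcyclopentane (C10, C1, C2, C3, C4) with an exocyclic C5 carbinol. The chain is cut at C6–C7 (enolate alkylation) and C5–C6 (MeLi on a carboxylic acid).
- Feature used: in the target, C5 lies between the quaternary carbons C4 (gem-dimethyl) and C10. A 1,2-shift of C4 from C10 to a cationic C5 therefore builds ring A by one-carbon expansion and places the charge on C10, exactly where ring B closes.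
- Forward: (1R,3S)-camphoric acid gives the cyclopentyl methyl ketone (C1–C6, C10, C18–C20). (S)-Citronellol gives the (E)-allylic bromide (C7–C9, C11–C17). The two are joined, C5 is reduced and mesylated, and one solvolysis makes ring A (expansion), then ring B, then the 7-ene.
- Stereochemistry: C3 comes from camphoric acid (Baeyer–Villiger with retention) and C13 from citronellol. C5 comes from a CBS reduction, relayed by inversion in the shift. C10 and C9 come from the chair closure of the (E)-alkene; the C10 centre of the cyclopentane is erased in the cation.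

Key step: step 15

Remark: labdane numbering (C1–C20) is used for all intermediates; the target is read as 3β,15-diacetoxylabd-7-ene with 5α-H, 9α-H, 10β-CH3 and 13S.

**Route**

Step 1
Reactants: 1 (1R,3S)-(+)-camphoric acid
Product: 2 (1R,5S)-1,8,8-trimethyl-3-oxabicyclo[3.2.1]octane-2,4-dione (camphoric anhydride)
Conditions: Ac2O, reflux
Reagents that add atoms: none
Why: Cyclodehydration of the cis-1,3-diacid to the cyclic anhydride (anhydride formation by acyl exchange) is the classical reaction of camphoric acid and leaves both stereocentres untouched.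

Step 2
Reactants: 2 camphoric anhydride
Product: 3 (1R,3S)-3-[methoxy(methyl)carbamoyl]-1,2,2-trimethylcyclopentane-1-carboxylic acid
Conditions: MeNHOMe·HCl, Et3N, DMAP (cat.), CH2Cl2, rt → 40 °C; acidic work-up
Reagents that add atoms: N,O-dimethylhydroxylamine hydrochloride CNOC.Cl
Why: Aminolysis of the unsymmetrical anhydride (nucleophilic acyl substitution) should occur at the carbonyl on the secondary carbon C3, because the other carbonyl is flanked by two quaternary carbons; this differentiates the two carboxyl groups in one step.

Step 3
Reactants: 3 Weinreb amide acid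
Product: 4 (1R,3S)-3-acetyl-1,2,2-trimethylcyclopentane-1-carboxylic acid
Conditions: MeMgBr (3 equiv), THF, 0 °C → rt; aq HCl
Reagents that add atoms: methylmagnesium bromide C[Mg]Br
Why: Weinreb ketone synthesis: after deprotonation of the acid, the Grignard reagent adds once to the N-methoxy-N-methylamide to give a chelated adduct that releases the methyl ketone only on work-up, while the magnesium carboxylate on the quaternary carbon is inert.

Step 4
Reactants: 4 keto acid
Product: 5 (1R,3S)-3-acetoxy-1,2,2-trimethylcyclopentane-1-carboxylic acid
Conditions: mCPBA, CF3CO2H (cat.), CH2Cl2, rt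
Reagents that add atoms: 3-chloroperoxybenzoic acid OOC(=O)c1cccc(Cl)c1
Why: Baeyer–Villiger oxidation, in which the secondary ring carbon migrates in preference to methyl and with retention, so the C3 carboxyl carbon of camphoric acid is exchanged for the C3 oxygen of the target with the (S) configuration already in place.

Step 5
Reactants: 5 acetoxy acid
Product: 6 1-[(1R,3S)-3-hydroxy-1,2,2-trimethylcyclopentyl]ethan-1-one
Conditions: MeLi (6 equiv), Et2O, 0 °C → rt; inverse quench into cold 1 M HCl
Reagents that add atoms: methyllithium [Li]C
Why: Ketone synthesis from a carboxylic acid and an organolithium: the acetate is cleaved, and the lithium carboxylate takes up one MeLi to give a dilithium gem-diolate that survives until the acidic quench, which gives the methyl ketone (C5, C6) on the quaternary C10 without touching either stereocentre.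

Step 6
Reactants: 6 hydroxy ketone
Product: 7 1-[(1R,3S)-3-(tert-butyldimethylsilyloxy)-1,2,2-trimethylcyclopentyl]ethan-1-one
Conditions: TBSOTf, 2,6-lutidine, CH2Cl2, −40 → 0 °C
Reagents that add atoms: tert-butyldimethylsilyl triflate CC(C)(C)[Si](C)(C)OS(=O)(=O)C(F)(F)F
Why: Silyl ether protection of the hindered secondary alcohol with the silyl triflate masks the only O–H before the enolate step, and 2,6-lutidine at low temperature does not enolise the methyl ketone.

Step 7
Reactants: 8 (S)-(−)-citronellol
Product: 9 (S)-1-(tert-butyldimethylsilyloxy)-3,7-dimethyloct-6-ene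
Conditions: TBSCl, imidazole, DMF, rt
Reagents that add atoms: tert-butyldimethylsilyl chloride CC(C)(C)[Si](C)(C)Cl
Why: Standard silyl ether protection of the primary alcohol, so that the chain tolerates the oxidation, bromination and enolate steps.

Step 8
Reactants: 9 citronellyl silyl ether
Product: 10 (2E,6S)-8-(tert-butyldimethylsilyloxy)-2,6-dimethyloct-2-en-1-ol
Conditions: SeO2 (cat.), t-BuOOH, CH2Cl2, 0 °C → rt, stopped at moderate conversion
Reagents that add atoms: tert-butyl hydroperoxide CC(C)(C)OO (the oxygen is relayed by the SeO2 catalyst)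
Why: SeO2-catalysed allylic oxidation (ene reaction, then [2,3]-sigmatropic shift) is selective for the (E)-methyl group of a trisubstituted gem-dimethyl alkene, which fixes the (E) geometry of the future C8=C9 alkene and makes C7 the reactive carbon.

Step 9
Reactants: 10 allylic alcohol
Product: 11 (2E,6S)-1-bromo-8-(tert-butyldimethylsilyloxy)-2,6-dimethyloct-2-ene
Conditions: CBr4, PPh3, CH2Cl2, 0 °C
Reagents that add atoms: carbon tetrabromide BrC(Br)(Br)Br
Why: Appel bromination of the primary allylic alcohol proceeds by SN2 at carbon, without allylic transposition or loss of alkene geometry.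

Step 10
Reactants: 7 silyloxy methyl ketone; 11 allylic bromide
Product: 13 (4E,8S)-10-(tert-butyldimethylsilyloxy)-1-[(1R,3S)-3-(tert-butyldimethylsilyloxy)-1,2,2-trimethylcyclopentyl]-4,8-dimethyldec-4-en-1-one, via lithium enolate 12 (not isolated)
Conditions: LiN(iPr)2 (LDA), THF, −78 °C; then 11, DMPU, −78 → −20 °C
Reagents that add atoms: none
Why: Alkylation of a ketone lithium enolate: 7 can enolise only towards its methyl group because the other α-carbon is quaternary, and the primary allylic bromide reacts by SN2, which forms the C6–C7 bond and joins the fragments with the (E)-alkene intact.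

Step 11
Reactants: 13 bis-silyl ether ketone
Product: 14 (4E,8S)-10-hydroxy-1-[(1R,3S)-3-hydroxy-1,2,2-trimethylcyclopentyl]-4,8-dimethyldec-4-en-1-one
Conditions: HF·pyridine, THF, 0 °C → rt
Reagents that add atoms: none
Why: Fluoride-mediated desilylation removes both silyl ethers (the primary one fast, the neopentyl-type secondary one more slowly) without touching the ketone or the trisubstituted alkene.

Step 12
Reactants: 14 diol ketone
Product: 15 (1S,3R)-3-[(4E,8S)-10-acetoxy-4,8-dimethyldec-4-enoyl]-2,2,3-trimethylcyclopentyl acetate
Conditions: Ac2O, pyridine, DMAP (cat.), CH2Cl2, rt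
Reagents that add atoms: acetic anhydride CC(=O)OC(C)=O
Why: DMAP-catalysed acetylation (nucleophilic acyl transfer) esterifies the primary and the hindered secondary alcohol, so both acetates of the target are in place before the cation chemistry, where esters are inert and do not participate.

Step 13
Reactants: 15 diacetate ketone
Product: 16 (1S,3R)-3-[(1S,4E,8S)-10-acetoxy-1-hydroxy-4,8-dimethyldec-4-en-1-yl]-2,2,3-trimethylcyclopentyl acetate
Conditions: (R)-2-methyl-CBS-oxazaborolidine (0.2 equiv), catecholborane, toluene, −78 → −30 °C; then MeOH, aq NaHCO3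
Reagents that add atoms: none
Why: Corey–Bakshi–Shibata reduction: the oxazaborolidine differentiates the tertiary-alkyl side (C10) from the primary-alkyl side (C6) as it does for pinacolone, so the (R)-catalyst should give the (S)-carbinol at C5 under reagent control, while catecholborane at low temperature leaves the alkene and the acetates alone.

Step 14
Reactants: 16 C5 alcohol
Product: 17 (1S,3R)-3-[(1S,4E,8S)-10-acetoxy-4,8-dimethyl-1-(methylsulfonyloxy)dec-4-en-1-yl]-2,2,3-trimethylcyclopentyl acetate
Conditions: MsCl, Et3N, CH2Cl2, −10 → 0 °C; used without purification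
Reagents that add atoms: methanesulfonyl chloride CS(=O)(=O)Cl
Why: Mesylate formation via the sulfene goes with retention at C5 and supplies the leaving group for the solvolysis.

Step 15
Reactants: 17 mesylate
Product: 20 (13S)-labd-7-ene-3β,15-diyl diacetate (CNP0251773.1), via ring-expanded C10 cation 18 (not isolated), via bicyclic C8 cation 19 (not isolated)
Conditions: 2,6-lutidine (2 equiv), (CF3)2CHOH (HFIP), 0.01 M, 0 → 25 °C
Reagents that add atoms: none
Why: Proposed new method: in the poorly nucleophilic, strongly ionising HFIP the neopentyl-type secondary mesylate should ionise only with help from the antiperiplanar C4–C10 bond, so that the quaternary C4 shifts from C10 to C5 (Wagner–Meerwein ring expansion of a cyclopentylcarbinyl to a cyclohexyl cation, the closest known type being the solvolytic rearrangement of pinacolyl-type sulfonates) and the tertiary cation 18 is left at C10; 18 is the same kind of cation through which monocyclic 1-methyl-2-(alkenyl)cyclohexenes are known to close ring B under acid, the second closest known type. Ring A is thus formed by one-carbon expansion of the camphoric acid cyclopentane and not by cyclisation, and ring B closes by 6-endo-trig attack of C9 of the (E)-alkene on C10 through a chair, giving the tertiary C8 cation 19, which loses the axial H7 to the buffer. C5 is set by inversion at the migration terminus, so the (S)-carbinol becomes the 5α-H centre in the right relation to the C3 acetate; C10 and C9 are set by the chair with the C5 chain equatorial and by the (E) geometry (trans fusion, 10β-CH3, 9α-H), and since C10 is planar in 18 its configuration in 17 should not be carried over. The step needs migration of C4 in preference to C1 or the C10 methyl, which the higher migratory aptitude of the tertiary carbon and the relief of strain between the adjacent quaternary C4 and C10 should secure, and it needs loss of H7 rather than H9 or a C17 proton, which kinetic deprotonation under 2,6-lutidine buffering should favour as in the formation of endocyclic trisubstituted alkenes of the α-ionone and drimenol type. The acetates are inert and, unlike a free or silylated C3 oxygen, cannot capture the C10 cation.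

**Compound list**

1 | (1R,3S)-(+)-camphoric acid | C[C@]1(CC[C@@H](C1(C)C)C(=O)O)C(=O)O | starting material
2 | (1R,5S)-1,8,8-trimethyl-3-oxabicyclo[3.2.1]octane-2,4-dione (camphoric anhydride) | C[C@@]12CC[C@@H](C1(C)C)C(=O)OC2=O | intermediate
3 | (1R,3S)-3-[methoxy(methyl)carbamoyl]-1,2,2-trimethylcyclopentane-1-carboxylic acid | C[C@]1(CC[C@@H](C1(C)C)C(=O)N(C)OC)C(=O)O | intermediate
4 | (1R,3S)-3-acetyl-1,2,2-trimethylcyclopentane-1-carboxylic acid | C[C@]1(CC[C@@H](C1(C)C)C(C)=O)C(=O)O | intermediate
5 | (1R,3S)-3-acetoxy-1,2,2-trimethylcyclopentane-1-carboxylic acid | C[C@]1(CC[C@@H](C1(C)C)OC(C)=O)C(=O)O | intermediate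
6 | 1-[(1R,3S)-3-hydroxy-1,2,2-trimethylcyclopentyl]ethan-1-one | C[C@]1(CC[C@@H](C1(C)C)O)C(C)=O | intermediate
7 | 1-[(1R,3S)-3-(tert-butyldimethylsilyloxy)-1,2,2-trimethylcyclopentyl]ethan-1-one | C[C@]1(CC[C@@H](C1(C)C)O[Si](C)(C)C(C)(C)C)C(C)=O | intermediate
8 | (S)-(−)-citronellol | C[C@@H](CCC=C(C)C)CCO | starting material
9 | (S)-1-(tert-butyldimethylsilyloxy)-3,7-dimethyloct-6-ene | C[C@@H](CCC=C(C)C)CCO[Si](C)(C)C(C)(C)C | intermediate
10 | (2E,6S)-8-(tert-butyldimethylsilyloxy)-2,6-dimethyloct-2-en-1-ol | C[C@@H](CC/C=C(\C)CO)CCO[Si](C)(C)C(C)(C)C | intermediate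
11 | (2E,6S)-1-bromo-8-(tert-butyldimethylsilyloxy)-2,6-dimethyloct-2-ene | C[C@@H](CC/C=C(\C)CBr)CCO[Si](C)(C)C(C)(C)C | intermediate
12 | lithium enolate of 7 (lithium 1-[(1R,3S)-3-(tert-butyldimethylsilyloxy)-1,2,2-trimethylcyclopentyl]ethen-1-olate) | C[C@]1(CC[C@@H](C1(C)C)O[Si](C)(C)C(C)(C)C)C(=C)O[Li] | intermediate
13 | (4E,8S)-10-(tert-butyldimethylsilyloxy)-1-[(1R,3S)-3-(tert-butyldimethylsilyloxy)-1,2,2-trimethylcyclopentyl]-4,8-dimethyldec-4-en-1-one | C[C@]1(CC[C@@H](C1(C)C)O[Si](C)(C)C(C)(C)C)C(=O)CC/C(C)=C/CC[C@H](C)CCO[Si](C)(C)C(C)(C)C | intermediate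
14 | (4E,8S)-10-hydroxy-1-[(1R,3S)-3-hydroxy-1,2,2-trimethylcyclopentyl]-4,8-dimethyldec-4-en-1-one | C[C@]1(CC[C@@H](C1(C)C)O)C(=O)CC/C(C)=C/CC[C@H](C)CCO | intermediate
15 | (1S,3R)-3-[(4E,8S)-10-acetoxy-4,8-dimethyldec-4-enoyl]-2,2,3-trimethylcyclopentyl acetate | C[C@]1(CC[C@@H](C1(C)C)OC(C)=O)C(=O)CC/C(C)=C/CC[C@H](C)CCOC(C)=O | intermediate
16 | (1S,3R)-3-[(1S,4E,8S)-10-acetoxy-1-hydroxy-4,8-dimethyldec-4-en-1-yl]-2,2,3-trimethylcyclopentyl acetate | C[C@]1(CC[C@@H](C1(C)C)OC(C)=O)[C@@H](O)CC/C(C)=C/CC[C@H](C)CCOC(C)=O | intermediate
17 | (1S,3R)-3-[(1S,4E,8S)-10-acetoxy-4,8-dimethyl-1-(methylsulfonyloxy)dec-4-en-1-yl]-2,2,3-trimethylcyclopentyl acetate | C[C@]1(CC[C@@H](C1(C)C)OC(C)=O)[C@@H](OS(C)(=O)=O)CC/C(C)=C/CC[C@H](C)CCOC(C)=O | intermediate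
18 | ring-expanded C10 cation (ring A formed, chain at C5), as its mesylate ion pair | C[C+]1CC[C@H](OC(C)=O)C(C)(C)[C@@H]1CC/C(C)=C/CC[C@H](C)CCOC(C)=O.CS(=O)(=O)[O-] | intermediate
19 | bicyclic C8 cation (labdan-8-yl cation), as its mesylate ion pair | CC(=O)OCC[C@@H](C)CC[C@H]1[C+](C)CC[C@H]2C(C)(C)[C@@H](OC(C)=O)CC[C@]12C.CS(=O)(=O)[O-] | intermediate
20 | (13S)-labd-7-ene-3β,15-diyl diacetate (CNP0251773.1) | CC(=O)OCC[C@@H](C)CC[C@H]1C(C)=CC[C@H]2C(C)(C)[C@@H](OC(C)=O)CC[C@]12C | target

**Totals and risks**

Total step count: 15. Longest linear sequence: 12 (steps 1–6 and 10–15).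

Steps most likely to fail:

Step 15 (proposed new method). Several things may go wrong. The C10 cation may lose a proton before the chain folds. The methyl group or C1 may migrate in place of C4. The ring closure may keep a memory of the precursor geometry and give some cis-fused product. Proton loss from C8 may be unselective. The fallback separates the two events and uses known chemistry, setting out from 17 and returning at 20. Acetolysis of 17 (AcOH, KOAc, 70 °C) should give, by the same assisted ring expansion followed by proton loss, the monocyclic 1(10)-ene diacetate F1 (a solvolytic Wagner–Meerwein rearrangement with elimination). F1 would then be cyclised under the established superacid conditions for ring B closure of monocyclic 1-methylcyclohexene precursors (ClSO3H, 2-nitropropane, −78 °C, then Et3N). Protonation at C1 regenerates the C10 cation without touching C5, and the 7-ene is the expected kinetic product.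

Step 13. Facial selectivity may be poor if the catalyst is mismatched with the adjacent quaternary C10, or the hindered ketone may reduce too slowly. The fallback replaces reagent control by separation and recycling, setting out from 15 and returning at 16. Reduction with NaBH4 (MeOH, 0 °C → rt) should give both C5 epimers, which are diastereomers and separable by chromatography. The (1S)-epimer is 16. The (1R)-epimeric alcohol F2 would be oxidised back to 15 with Dess–Martin periodinane and resubmitted.

Step 5. The methyl ketone may take up a further MeLi to give the tertiary alcohol, or addition to the very hindered lithium carboxylate may be incomplete. The fallback avoids the carboxylate, setting out from 5 and returning at 6. The acid is converted with (COCl)2 and DMF (cat.) into the acid chloride F3. Me2CuLi (Et2O, −78 °C) acylates once and leaves the acetate, to give the acetoxy methyl ketone F4. Methanolysis (K2CO3, MeOH, rt) then gives 6.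

**Further compounds**

F1 | step 15 | (1S,3R)-3-[(3E,7S)-9-acetoxy-3,7-dimethylnon-3-en-1-yl]-2,2,4-trimethylcyclohex-4-en-1-yl acetate | CC1=CC[C@H](OC(C)=O)C(C)(C)[C@@H]1CC/C(C)=C/CC[C@H](C)CCOC(C)=O
F2 | step 13 | (1S,3R)-3-[(1R,4E,8S)-10-acetoxy-1-hydroxy-4,8-dimethyldec-4-en-1-yl]-2,2,3-trimethylcyclopentyl acetate | C[C@]1(CC[C@@H](C1(C)C)OC(C)=O)[C@H](O)CC/C(C)=C/CC[C@H](C)CCOC(C)=O
F3 | step 5 | (1R,3S)-3-acetoxy-1,2,2-trimethylcyclopentane-1-carbonyl chloride | C[C@]1(CC[C@@H](C1(C)C)OC(C)=O)C(=O)Cl
F4 | step 5 | (1S,3R)-3-acetyl-2,2,3-trimethylcyclopentyl acetate | C[C@]1(CC[C@@H](C1(C)C)OC(C)=O)C(C)=O
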